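At 60 °C the cedar flask, the one asked about, sat near 19.8% target from 25.0 min to 180 min, and the hotter larch flask sat near 8.4% on less reagent.

| flask | starting material | reagent | second substrate | free catalyst | temperature | remark | time |
|---|---|---|---|---|---|---|---|
| cedar | 0.010 M | 0.015 M | 0.020 M | 0.15 mM | 60 °C | the very flask that is asked about, followed so far |  |
| larch | 0.010 M | 0.0075 M | 0.020 M | 0.15 mM | 66 °C | run made earlier |  |
| flask | 0.010 M | 0.0150 M | 0.0200 M | 0.15 mM | 60 °C |  | 4.0 h |

| run | time / min | target / % |
|---|---|---|
| cedar | 15.0 | 18.3 |
| cedar | 25.0 | 19.5 |
| cedar | 40.0 | 19.7 |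
| cedar | 50.0 | 19.2 |
| cedar | 80.0 | 20.3 |
| cedar | 120 | 19.9 |
| cedar | 180 | 19.8 |
| larch | 1.00 | 4.3 |
| larch | 3.00 | 7.1 |
| larch | 6.00 | 7.2 |
| larch | 8.00 | 8.0 |
| larch | 12.0 | 7.5 |
| larch | 15.0 | 9.0 |
| larch | 20.0 | 8.4 |

(standard deviation of a reading: 0.5 percentage points)

- target taken out counts as made
- additions bring no volume worth counting

- violet: at 4.0 h add free catalyst, 100% of the amount charged, then wait 8.0 h
- blue: at 4.0 h add reagent, 100% of the amount charged, then wait 8.0 h
- amber: at 4.0 h raise the temperature by 10 K, then wait 8.0 h
- grey: change nothing and wait 8.0 h more
- green: at 4.0 h take out 90% of the target then present, then wait 8.0 h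

- target, in percent of the starting material first charged, at 4.0 h
- the remedy with the largest gain of target, or "none" below 2 percentage points (violet / blue / amber / grey / green / none)
- target present, with what was taken out counted in, in percent of the starting material first charged, after amber
- target present, with what was taken out counted in, in percent of the starting material first charged, after green

My bench rule for a reaction that stops with material in hand was that the catalyst has died after a set number of turnovers. Cedar's catalyst is 1.50% of its starting material, so cedar read 13.2 turnovers, while larch read 5.60. The rule broke there: cedar's count was 2.36 times larch's, and its reagent charge was 2.00 times larch's.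

So I compared rates at one moment. Target forms at a rate that goes with reagent and catalyst, and I assumed that catalyst is lost at a rate that ignores reagent, so target per catalyst lost goes with reagent. I carried the turnover budget, a turnover number per equivalent of reagent: 8.80 from cedar, and a reading of 7.47 from larch. Then I asked how this drifts. Subtracting what the target took from the charge, I reckoned 1.30 equivalents of reagent for cedar, so I expected violet to gain 17 percentage points. With the catalyst lost, as I assumed, I expected grey, blue, amber and green to gain nothing.

The forecast read the plateau differently: “That fits a reversible, exothermic reaction”. It gave 19.8% now, 12.5% after amber and 33% after green, and it named green as best where I named violet.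

The flask gave 19.4% at 4.0 h, and violet came out best with 6.5 points gained, less than my 17 points. Amber gave 19.4% and green 19.4%.

    starting material + reagent + free catalyst → free catalyst + target (k = 810 M⁻² s⁻¹, Ea = 38.0 kJ mol⁻¹)
    second substrate + reagent + free catalyst → free catalyst + second product (k = 200 M⁻² s⁻¹, Ea = 44.0 kJ mol⁻¹)
    free catalyst → spent catalyst A (k = 0.00410 s⁻¹, Ea = 89.0 kJ mol⁻¹)
    2 free catalyst → spent catalyst B (k = 13.0 M⁻¹ s⁻¹, Ea = 43.0 kJ mol⁻¹)
    reagent ⇌ dormant form (K = 1.70, k = 0.00170 s⁻¹, Ea = 105 kJ mol⁻¹, ΔH = 29.0 kJ mol⁻¹)
    (constants at 60 °C)

Turned back, the budget says violet's gain met 0.493 equivalents of reagent. At 4.0 h the flask held 0.445 equivalents free, 30% of its charge, and dormant form stood at 50.5% of that charge. For the neighbour charged with 6.00 equiv of reagent the budget gives 79.2%; that neighbour gave 58.4%, with 41.6% of its starting material still there.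

All runs were generated by integration from invented constants; scatter was added.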